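**Retrosynthetic overview**
- Target ⇐ cis-β-lactone carboxylic acid: the anhydride C–O bond is made last, by passing the lactone acyl group to the tethered carboxyl. The same event frees the secondary alcohol, so no O-protection is used.
- cis-β-Lactone ⇐ β,γ-unsaturated aldehyde + the ketene from allyl succinyl chloride (cinchona/LiI-catalysed [2+2]; sets both stereocentres).
- The E-enal is carried as its dimethyl acetal; the trisubstituted olefin comes from a Wittig reaction of an α-keto acetal with a 3-oxidopropyl ylide, and the E geometry is fixed by acid equilibration on unmasking.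
- Keto acetal ⇐ (2E,6E)-farnesyl bromide + the enolate of pyruvaldehyde dimethyl acetal.
- Ring order: oxetan-2-one first; oxolane-2,5-dione (the anhydride) last, formed as the four-membered ring opens.

Assumption: O-trimethylsilylquinidine is taken as the pseudoenantiomer that gives the (2R,3S)-lactone 14 (by analogy with silylated quinidine in ketene–aldehyde cycloadditions); if the first run shows the opposite sense, O-trimethylsilylquinine replaces it with nothing else changed.

**Route**

Step 1
Reactants: 1 (2E,6E)-farnesyl bromide; 2 1,1-dimethoxypropan-2-one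
Product: 4 (5E,9E)-1,1-dimethoxy-6,10,14-trimethylpentadeca-5,9,13-trien-2-one, via lithium enolate 3 (not isolated)
Conditions: 2 (2 equiv), LiN(iPr)2, THF, −78 °C; then 1, DMPU, −78 → 0 °C
Reagents that add atoms: none
Why: The kinetic lithium enolate forms at the methyl group and displaces the primary allylic bromide by SN2 (ketone enolate alkylation), leaving both E olefins untouched; excess enolate limits dialkylation.

Step 2
Reactants: 4 (5E,9E)-1,1-dimethoxy-6,10,14-trimethylpentadeca-5,9,13-trien-2-one; 5 (3-hydroxypropyl)triphenylphosphonium bromide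
Product: 7 (3Z,7E,11E)-4-(dimethoxymethyl)-8,12,16-trimethylheptadeca-3,7,11,15-tetraen-1-ol, via oxido ylide 6 (not isolated)
Conditions: 5 (1.5 equiv), KN(SiMe3)2 (3 equiv), THF, 0 °C; then 4, −78 → 23 °C
Reagents that add atoms: none
Why: Wittig olefination of the α,α-dialkoxy ketone with a non-stabilised ylide gives the trisubstituted alkene, mainly Z (acetal carbon cis to the new chain); any minor E isomer converges to the same enal in step 6.

Step 3
Reactants: 7 (3Z,7E,11E)-4-(dimethoxymethyl)-8,12,16-trimethylheptadeca-3,7,11,15-tetraen-1-ol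
Product: 8 (3Z,7E,11E)-4-(dimethoxymethyl)-8,12,16-trimethylheptadeca-3,7,11,15-tetraenal
Conditions: Dess–Martin periodinane, pyridine, CH2Cl2, 0 °C; used at once without purification
Reagents that add atoms: none
Why: Buffered Dess–Martin oxidation is mild enough to give the β,γ-unsaturated aldehyde without acetal loss or migration of the olefin into conjugation.

Step 4
Reactants: 9 succinic anhydride; 10 allyl alcohol
Product: 12 allyl 4-chloro-4-oxobutanoate, via monoallyl succinate 11 (not isolated)
Conditions: toluene, 100 °C; then (COCl)2, DMF (cat.), CH2Cl2, 0 → 23 °C; concentrate and use directly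
Reagents that add atoms: oxalyl chloride, ClC(=O)C(=O)Cl
Why: Alcoholysis of the cyclic anhydride gives the half-ester, and oxalyl chloride/DMF (Vilsmeier-type activation) turns the free acid into the acid chloride.

Step 5
Reactants: 8 (3Z,7E,11E)-4-(dimethoxymethyl)-8,12,16-trimethylheptadeca-3,7,11,15-tetraenal; 12 allyl 4-chloro-4-oxobutanoate
Product: 14 allyl 2-{(2R,3S)-2-[(2Z,6E,10E)-3-(dimethoxymethyl)-7,11,15-trimethylhexadeca-2,6,10,14-tetraen-1-yl]-4-oxooxetan-3-yl}acetate (cis-β-lactone), via ketene 13 (not isolated)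
Conditions: O-trimethylsilylquinidine (15 mol %), LiI (3 equiv), iPr2NEt (2.5 equiv), CH2Cl2/Et2O 10:1, −78 °C; slow addition of 12
Reagents that add atoms: none
Why: Cinchona alkaloid/lithium salt-catalysed acyl halide–aldehyde cyclocondensation (Wynberg-type ketene–aldehyde [2+2]): the chiral ammonium enolate adds to the lithium-activated aldehyde through a closed transition state and the aldolate closes on the acylammonium, giving the cis-lactone and setting both stereocentres under catalyst control.

Step 6
Reactants: 14 allyl 2-{(2R,3S)-2-[(2Z,6E,10E)-3-(dimethoxymethyl)-7,11,15-trimethylhexadeca-2,6,10,14-tetraen-1-yl]-4-oxooxetan-3-yl}acetate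
Product: 16 allyl 2-{(2R,3S)-2-[(2E,6E,10E)-3-formyl-7,11,15-trimethylhexadeca-2,6,10,14-tetraen-1-yl]-4-oxooxetan-3-yl}acetate, via Z-enal lactone 15 (not isolated)
Conditions: SiO2, 10% aq. oxalic acid, CH2Cl2, 23 °C, until the Z/E ratio is constant
Reagents that add atoms: water, O
Why: Mild acid hydrolysis of the allylic dimethyl acetal gives the Z-enal, which equilibrates under the same acid to the thermodynamically favoured E-2-alkyl-2-enal (angelic-to-tiglic type isomerisation); the lactone, the allyl ester and both stereocentres are not touched.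

Step 7
Reactants: 16 allyl 2-{(2R,3S)-2-[(2E,6E,10E)-3-formyl-7,11,15-trimethylhexadeca-2,6,10,14-tetraen-1-yl]-4-oxooxetan-3-yl}acetate
Product: 18 (S)-3-[(1R,3E,7E,11E)-4-formyl-1-hydroxy-8,12,16-trimethylheptadeca-3,7,11,15-tetraen-1-yl]oxolane-2,5-dione, via lactone acid 17 (not isolated)
Conditions: Pd(PPh3)4 (3 mol %), p-TolSO2H (1.1 equiv), dry CH2Cl2, 23 °C; then 2-pyridone (20 mol %), 35 °C; rapid filtration through acid-washed silica, no amines or alcohols
Reagents that add atoms: none
Why: Proposed new method: after a standard Tsuji–Trost deallylation (zerovalent palladium, sulfinic acid as allyl acceptor), the tethered carboxylic acid adds 5-exo-trig to the strained β-lactone carbonyl to give a cis-fused hemi-orthoester, and 2-pyridone, acting as a ditopic proton shuttle as it does in mutarotation and ester aminolysis, relays the proton to the ring oxygen so that the four-membered ring opens to the five-membered anhydride and the free secondary alcohol; relief of β-lactone strain (about 23 kcal/mol) pays for making an anhydride from an ester and an acid, no bond to either stereocentre is broken so both are retained, and the non-basic medium disfavours carboxylate SN2 attack at the alkyl carbon and onward rearrangement to the γ-lactone acid (which needs a bridged tetrahedral intermediate); the closest known reaction types are acyl C–O alcoholysis and aminolysis of β-lactones, β-to-γ/δ translactonisation of hydroxyalkyl β-lactones, and anhydride formation from carboxylic acids and enol esters.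

**Compound list**

1 | (2E,6E)-farnesyl bromide | CC(C)=CCC/C(C)=C/CC/C(C)=C/CBr | starting material
2 | 1,1-dimethoxypropan-2-one (pyruvaldehyde dimethyl acetal) | CC(=O)C(OC)OC | starting material
3 | lithium 3,3-dimethoxyprop-1-en-2-olate (enolate of 2) | [Li+].[O-]C(=C)C(OC)OC | intermediate
4 | (5E,9E)-1,1-dimethoxy-6,10,14-trimethylpentadeca-5,9,13-trien-2-one | CC(C)=CCC/C(C)=C/CC/C(C)=C/CCC(=O)C(OC)OC | intermediate
5 | (3-hydroxypropyl)triphenylphosphonium bromide | OCCC[P+](c1ccccc1)(c1ccccc1)c1ccccc1.[Br-] | starting material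
6 | potassium 3-(triphenylphosphoranylidene)propan-1-olate (oxido ylide) | [K+].[O-]CCC=P(c1ccccc1)(c1ccccc1)c1ccccc1 | intermediate
7 | (3Z,7E,11E)-4-(dimethoxymethyl)-8,12,16-trimethylheptadeca-3,7,11,15-tetraen-1-ol | CC(C)=CCC/C(C)=C/CC/C(C)=C/CC/C(C(OC)OC)=C/CCO | intermediate
8 | (3Z,7E,11E)-4-(dimethoxymethyl)-8,12,16-trimethylheptadeca-3,7,11,15-tetraenal | CC(C)=CCC/C(C)=C/CC/C(C)=C/CC/C(C(OC)OC)=C/CC=O | intermediate
9 | succinic anhydride | O=C1CCC(=O)O1 | starting material
10 | allyl alcohol | C=CCO | starting material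
11 | 4-(allyloxy)-4-oxobutanoic acid (monoallyl succinate) | C=CCOC(=O)CCC(=O)O | intermediate
12 | allyl 4-chloro-4-oxobutanoate | C=CCOC(=O)CCC(=O)Cl | intermediate
13 | allyl 4-oxobut-3-enoate (ketene) | C=CCOC(=O)CC=C=O | intermediate
14 | allyl 2-{(2R,3S)-2-[(2Z,6E,10E)-3-(dimethoxymethyl)-7,11,15-trimethylhexadeca-2,6,10,14-tetraen-1-yl]-4-oxooxetan-3-yl}acetate | CC(C)=CCC/C(C)=C/CC/C(C)=C/CC/C(C(OC)OC)=C/C[C@H]1OC(=O)[C@H]1CC(=O)OCC=C | intermediate
15 | allyl 2-{(2R,3S)-2-[(2Z,6E,10E)-3-formyl-7,11,15-trimethylhexadeca-2,6,10,14-tetraen-1-yl]-4-oxooxetan-3-yl}acetate | CC(C)=CCC/C(C)=C/CC/C(C)=C/CC/C(C=O)=C/C[C@H]1OC(=O)[C@H]1CC(=O)OCC=C | intermediate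
16 | allyl 2-{(2R,3S)-2-[(2E,6E,10E)-3-formyl-7,11,15-trimethylhexadeca-2,6,10,14-tetraen-1-yl]-4-oxooxetan-3-yl}acetate | CC(C)=CCC/C(C)=C/CC/C(C)=C/CC/C(C=O)=C\C[C@H]1OC(=O)[C@H]1CC(=O)OCC=C | intermediate
17 | 2-{(2R,3S)-2-[(2E,6E,10E)-3-formyl-7,11,15-trimethylhexadeca-2,6,10,14-tetraen-1-yl]-4-oxooxetan-3-yl}acetic acid | CC(C)=CCC/C(C)=C/CC/C(C)=C/CC/C(C=O)=C\C[C@H]1OC(=O)[C@H]1CC(=O)O | intermediate
18 | (S)-3-[(1R,3E,7E,11E)-4-formyl-1-hydroxy-8,12,16-trimethylheptadeca-3,7,11,15-tetraen-1-yl]oxolane-2,5-dione | CC(C)=CCC/C(C)=C/CC/C(C)=C/CC/C(C=O)=C\C[C@@H](O)[C@@H]1CC(=O)OC1=O | target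

**Step count and risks**

Total steps: 7. Longest linear sequence: 6 (steps 1, 2, 3, 5, 6, 7); step 4 is a one-step side branch.

Step 7 (the new acyl transfer). It may be slow, may follow the alkyl-oxygen path, or the product may go on to the γ-lactone acid. The fallback uses known chemistry, sets out from 16 and comes back at 18. LiOH in aqueous THF at 0 °C cleaves the allyl ester and opens the lactone at the acyl carbon with retention, giving dilithium (S)-2-[(1R,3E,7E,11E)-4-formyl-1-hydroxy-8,12,16-trimethylheptadeca-3,7,11,15-tetraen-1-yl]butanedioate F4, which is never acidified so that it cannot lactonise. Triethylsilyl triflate and 2,6-lutidine give the tris(triethylsilyl) derivative F5, whose two silyl esters hydrolyse on work-up at pH 5–6 to leave the silyl ether diacid F6. DCC in CH2Cl2 at 0 °C closes the silyl ether anhydride F7, and HF·pyridine in THF at 0 °C removes the silyl group to give 18.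

Step 5 (cyclocondensation on a β,γ-unsaturated aldehyde). The amine base may move the olefin into conjugation, or the ester-bearing ketene may give lower selectivity than simple ketenes. The fallback sets out from 8 and 12 and comes back at 14. Acid chloride 12 acylates lithiated (S)-4-benzyloxazolidin-2-one to give (S)-4-benzyl-3-[4-(allyloxy)-4-oxobutanoyl]oxazolidin-2-one F1. Its Z-boron enolate (Bu2BOTf, iPr2NEt, CH2Cl2, −78 °C) adds to 8 in an Evans syn aldol to give the (2S,3R) aldol imide F2. LiOH/H2O2 removes the auxiliary to give the β-hydroxy acid F3, and carboxyl activation with PhSO2Cl in pyridine closes it with retention to the same cis-lactone 14.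

Step 6 (acetal hydrolysis with Z-to-E equilibration beside a β-lactone and a polyene). Equilibration may be incomplete, or prolonged acid may damage the lactone or trigger cyclisation of the polyene onto the protonated enal. The fallback sets out from 14 and comes back at 16. Hydrolysis is stopped at the kinetic stage (LiBF4, wet MeCN, 0 °C) and the Z-enal 15 is isolated. It is then isomerised in a separate, acid-free operation by reversible conjugate addition of a Lewis-base catalyst (DABCO, 10 mol %, CHCl3, 23 °C), which acts only on the enal; no new compound is made (none, F0).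

**Further compounds**

F1 | step 5 | (S)-4-benzyl-3-[4-(allyloxy)-4-oxobutanoyl]oxazolidin-2-one | C=CCOC(=O)CCC(=O)N1[C@@H](Cc2ccccc2)COC1=O
F2 | step 5 | (S)-4-benzyl-3-[(2S,3R,5Z,9E,13E)-2-[2-(allyloxy)-2-oxoethyl]-6-(dimethoxymethyl)-3-hydroxy-10,14,18-trimethylnonadeca-5,9,13,17-tetraenoyl]oxazolidin-2-one | CC(C)=CCC/C(C)=C/CC/C(C)=C/CC/C(C(OC)OC)=C/C[C@@H](O)[C@H](CC(=O)OCC=C)C(=O)N1[C@@H](Cc2ccccc2)COC1=O
F3 | step 5 | (2S,3R,5Z,9E,13E)-2-[2-(allyloxy)-2-oxoethyl]-6-(dimethoxymethyl)-3-hydroxy-10,14,18-trimethylnonadeca-5,9,13,17-tetraenoic acid | CC(C)=CCC/C(C)=C/CC/C(C)=C/CC/C(C(OC)OC)=C/C[C@@H](O)[C@H](CC(=O)OCC=C)C(=O)O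
F0 | step 6 | none | none
F4 | step 7 | dilithium (S)-2-[(1R,3E,7E,11E)-4-formyl-1-hydroxy-8,12,16-trimethylheptadeca-3,7,11,15-tetraen-1-yl]butanedioate | CC(C)=CCC/C(C)=C/CC/C(C)=C/CC/C(C=O)=C\C[C@@H](O)[C@H](CC(=O)[O-])C(=O)[O-].[Li+].[Li+]
F5 | step 7 | bis(triethylsilyl) (S)-2-[(1R,3E,7E,11E)-4-formyl-8,12,16-trimethyl-1-(triethylsilyloxy)heptadeca-3,7,11,15-tetraen-1-yl]butanedioate | CC(C)=CCC/C(C)=C/CC/C(C)=C/CC/C(C=O)=C\C[C@@H](O[Si](CC)(CC)CC)[C@H](CC(=O)O[Si](CC)(CC)CC)C(=O)O[Si](CC)(CC)CC
F6 | step 7 | (S)-2-[(1R,3E,7E,11E)-4-formyl-8,12,16-trimethyl-1-(triethylsilyloxy)heptadeca-3,7,11,15-tetraen-1-yl]butanedioic acid | CC(C)=CCC/C(C)=C/CC/C(C)=C/CC/C(C=O)=C\C[C@@H](O[Si](CC)(CC)CC)[C@H](CC(=O)O)C(=O)O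
F7 | step 7 | (S)-3-[(1R,3E,7E,11E)-4-formyl-8,12,16-trimethyl-1-(triethylsilyloxy)heptadeca-3,7,11,15-tetraen-1-yl]oxolane-2,5-dione | CC(C)=CCC/C(C)=C/CC/C(C)=C/CC/C(C=O)=C\C[C@@H](O[Si](CC)(CC)CC)[C@@H]1CC(=O)OC1=O
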